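**Plan**

- Retrosynthesis: the two N1–C(tert-prenyl) bonds and the two C2=C3 double bonds are taken back to a meso 3,3'-methylenebis(indoline). In each indoline the benzene ring is then cut at C3a–C7a and C4–C5, and last the two N1–C2 bonds are cut.
- Enabling feature: in each indole, C7a, C7, C6 and C5 map onto C2 to C5 of a furan-2-amine whose nitrogen is N1, C3a and C4 map onto a vinyl group on C3, and the ring oxygen is the only atom lost, as water.
- Forward: norbornadiene gives the C9 chain (dihydroxylation, ethenolysis, glycol cleavage and reduction), both Boc-aminofurans are attached by N-alkylation, and one thermolysis closes all four rings (two pyrrolidines, two benzene rings).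
- End game: Boc removal, copper-catalysed N-propargylation, semihydrogenation to the tert-prenyl groups, dehydrogenation of both indolines to the indoles.
- Stereochemistry: the target has no stereocentre. The two C3 centres carried along are the meso pair fixed by the cis-fused norbornene and are erased in the last step.

Key step: step 7

Remark: the intermediates between the ring-opened diol and the last indoline are written as the single meso diastereomer delivered by the norbornene. Partial epimerisation at the dialdehyde stage would be harmless, because both centres become sp2 in the last step.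

**Route**

Step 1
Reactants: 1 furan-2-carboxylic acid (2-furoic acid)
Product: 4 tert-butyl furan-2-ylcarbamate, via furan-2-carbonyl azide 2 (not isolated), via 2-isocyanatofuran 3 (not isolated)
Conditions: DPPA, Et3N, t-BuOH, 85 °C
Reagents that add atoms: diphenylphosphoryl azide, [N-]=[N+]=NP(=O)(Oc1ccccc1)Oc1ccccc1; tert-butanol, CC(C)(C)O
Why: Curtius rearrangement, in which the acyl azide formed from the acid and DPPA loses N2 on heating and tert-butanol traps the isocyanate as the Boc carbamate, the stable and storable form of 2-aminofuran.

Step 2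
Reactants: 5 bicyclo[2.2.1]hepta-2,5-diene (norbornadiene, 3 equiv)
Product: 6 exo,cis-bicyclo[2.2.1]hept-5-ene-2,3-diol
Conditions: OsO4 (1 mol%), NMO (1 equiv), acetone/H2O, 0 °C to rt
Reagents that add atoms: N-methylmorpholine N-oxide, C[N+]1([O-])CCOCC1; water, O
Why: Upjohn dihydroxylation, in which OsO4 adds once from the exo face of the strained diene kept in excess, so that one alkene remains for ring opening and the cis-diol marks the bond to be cut later.

Step 3
Reactants: 6 exo,cis-bicyclo[2.2.1]hept-5-ene-2,3-diol; 7 ethylene (1 atm)
Product: 8 (1R,2S,3S,5R)-3,5-diethenylcyclopentane-1,2-diol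
Conditions: RuCl2(=CHPh)(PCy3)2 (first-generation Grubbs catalyst, 2 mol%), CH2Cl2 (0.02 M), rt
Reagents that add atoms: none
Why: Ring-opening cross-metathesis with ethylene (ethenolysis) is driven by release of norbornene strain, dilution under ethylene holds back polymerisation, the ruthenium carbene tolerates free hydroxyl groups, and the cis relation of the two new vinyl groups is fixed by the bicycle.

Step 4
Reactants: 8 (1R,2S,3S,5R)-3,5-diethenylcyclopentane-1,2-diol
Product: 10 (2R,4S)-2,4-diethenylpentane-1,5-diol, via (2R,4S)-2,4-diethenylpentanedial 9 (not isolated)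
Conditions: NaIO4, THF/H2O (pH 7), 0 °C; then NaBH4 (excess), 0 °C
Reagents that add atoms: none
Why: Malaprade glycol cleavage of the cis-diol gives the dialdehyde, which NaBH4 should reduce in the same pot before its α-vinyl centres can epimerise or the double bonds move into conjugation, so the meso relation set by the ring is kept.

Step 5
Reactants: 10 (2R,4S)-2,4-diethenylpentane-1,5-diol
Product: 11 (2R,4S)-2,4-diethenylpentane-1,5-diyl dimethanesulfonate
Conditions: MsCl, Et3N, CH2Cl2, 0 °C
Reagents that add atoms: methanesulfonyl chloride, CS(=O)(=O)Cl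
Why: Sulfonylation of the two primary alcohols gives a stable bis-electrophile without touching the stereocentres, and unlike phosphine-based halogenation it cannot close the 1,5-diol to a tetrahydropyran.

Step 6
Reactants: 4 tert-butyl furan-2-ylcarbamate (2.5 equiv); 11 (2R,4S)-2,4-diethenylpentane-1,5-diyl dimethanesulfonate
Product: 12 di-tert-butyl [(2R,4S)-2,4-diethenylpentane-1,5-diyl]bis[(furan-2-yl)carbamate]
Conditions: NaH, DMF, 0 °C; then 11, Bu4NI (cat.), 60 °C
Reagents that add atoms: none
Why: N-Alkylation (SN2) of the sodium salt of a furan-2-ylcarbamate with primary electrophiles in DMF is the standard entry to N-alkenyl-2-amidofurans, iodide catalysis (Finkelstein exchange in the flask) speeds substitution at the β-branched carbons, and 60 °C lies far below the onset of cycloaddition.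

Step 7
Reactants: 12 di-tert-butyl [(2R,4S)-2,4-diethenylpentane-1,5-diyl]bis[(furan-2-yl)carbamate]
Product: 15 di-tert-butyl (3R,3'S)-3,3'-methylenebis(2,3-dihydro-1H-indole-1-carboxylate), via bis-oxanorbornene cycloadduct 13 (not isolated), via bis-cyclohexadienol 14 (not isolated)
Conditions: PhMe (0.01 M, degassed), 165 °C, sealed tube
Reagents that add atoms: none
Why: On heating, each N-Boc-2-aminofuran acts as the diene of an intramolecular Diels–Alder reaction of furan with the vinyl group held three atoms away (N1–C2–C3), so that furan C2 bonds to the internal alkene carbon (C7a–C3a) and furan C5 to the terminal one (C5–C4); the nitrogen lone pair then opens the oxygen bridge of 13, proton loss from C3a gives dienol 14, and loss of water leaves the benzene ring. The closest known reaction is the thermal cycloaddition, ring opening and dehydration of tert-butyl but-3-enyl(furan-2-yl)carbamates to N-Boc-indolines, here run at both ends of one chain. Each five-membered nitrogen ring closes through the C3a–C7a bond as the tether-fused ring of a type 1 intramolecular [4+2] addition, and each six-membered carbocycle closes through the concerted pair of bonds C3a–C7a and C4–C5. No lasting stereocentre is made, since the bridgehead and carbinol centres of 13 and 14 vanish on aromatisation and C3 and C3' keep the meso configuration of 12. The step needs each furan to take its own vinyl group and the opened adduct to dehydrate instead of shifting hydride to a ketone; the first is secured by the tether (a five-membered ring to the near alkene against a seven-membered ring to the far one) and by dilution, the second by the hydrogen on C3a, whose loss starts the aromatisation.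

Step 8
Reactants: 15 di-tert-butyl (3R,3'S)-3,3'-methylenebis(2,3-dihydro-1H-indole-1-carboxylate)
Product: 16 (3R,3'S)-3,3'-methylenebis(2,3-dihydro-1H-indole)
Conditions: TFA, CH2Cl2, 0 °C to rt; aq. NaHCO3
Reagents that add atoms: none
Why: Acidolysis of the tert-butyl carbamates (loss of isobutene and CO2) frees both indoline nitrogens, and the indoline rings and the C3–H centres are stable to TFA.

Step 9
Reactants: 16 (3R,3'S)-3,3'-methylenebis(2,3-dihydro-1H-indole); 17 3-chloro-3-methylbut-1-yne (4 equiv)
Product: 18 (3R,3'S)-3,3'-methylenebis[1-(2-methylbut-3-yn-2-yl)-2,3-dihydro-1H-indole]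
Conditions: CuCl (10 mol%), Et3N, THF, 0 °C to rt
Reagents that add atoms: none
Why: Copper-catalysed propargylic amination, in which the copper acetylide of the tertiary propargylic chloride ionises to an allenylidene-type electrophile that the secondary indoline nitrogen captures at the tertiary carbon, is the established first stage of N-tert-prenylation and works on indolines where indoles fail.

Step 10
Reactants: 18 (3R,3'S)-3,3'-methylenebis[1-(2-methylbut-3-yn-2-yl)-2,3-dihydro-1H-indole]
Product: 19 (3R,3'S)-3,3'-methylenebis[1-(2-methylbut-3-en-2-yl)-2,3-dihydro-1H-indole]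
Conditions: H2 (1 atm), Pd/CaCO3 poisoned with Pb(OAc)2 (Lindlar catalyst), quinoline, EtOAc, rt
Reagents that add atoms: none
Why: Lindlar semihydrogenation should stop at the alkene because the poisoned palladium surface binds the terminal alkyne far more strongly than the vinyl group formed, and the indoline and arene rings are not reduced.

Step 11
Reactants: 19 (3R,3'S)-3,3'-methylenebis[1-(2-methylbut-3-en-2-yl)-2,3-dihydro-1H-indole]
Product: 20 polonidine A, 3,3'-methylenebis[1-(2-methylbut-3-en-2-yl)-1H-indole]
Conditions: MnO2 (activated, excess), CH2Cl2, rt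
Reagents that add atoms: none
Why: Dehydrogenation of N-alkylindolines with activated MnO2 is driven by aromatisation of the pyrrole ring, removes both C3 stereocentres, and leaves the isolated terminal alkenes alone.

**Compound list**

1 | furan-2-carboxylic acid (2-furoic acid) | O=C(O)c1ccco1 | starting material
2 | furan-2-carbonyl azide | [N-]=[N+]=NC(=O)c1ccco1 | intermediate (not isolated)
3 | 2-isocyanatofuran | O=C=Nc1ccco1 | intermediate (not isolated)
4 | tert-butyl furan-2-ylcarbamate | CC(C)(C)OC(=O)Nc1ccco1 | intermediate
5 | bicyclo[2.2.1]hepta-2,5-diene (norbornadiene) | C1=CC2C=CC1C2 | starting material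
6 | exo,cis-bicyclo[2.2.1]hept-5-ene-2,3-diol (meso, (1R,2R,3S,4S)) | O[C@@H]1[C@H](O)[C@H]2C=C[C@@H]1C2 | intermediate
7 | ethylene | C=C | starting material
8 | (1R,2S,3S,5R)-3,5-diethenylcyclopentane-1,2-diol (meso; vinyl groups cis to each other and trans to the cis-diol) | O[C@@H]1[C@H](O)[C@@H](C=C)C[C@H]1C=C | intermediate
9 | (2R,4S)-2,4-diethenylpentanedial (meso) | O=C[C@@H](C=C)C[C@@H](C=C)C=O | intermediate (not isolated)
10 | (2R,4S)-2,4-diethenylpentane-1,5-diol (meso) | OC[C@@H](C=C)C[C@@H](C=C)CO | intermediate
11 | (2R,4S)-2,4-diethenylpentane-1,5-diyl dimethanesulfonate | CS(=O)(=O)OC[C@@H](C=C)C[C@@H](C=C)COS(C)(=O)=O | intermediate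
12 | di-tert-butyl [(2R,4S)-2,4-diethenylpentane-1,5-diyl]bis[(furan-2-yl)carbamate] | CC(C)(C)OC(=O)N(c1ccco1)C[C@@H](C=C)C[C@@H](C=C)CN(C(=O)OC(C)(C)C)c1ccco1 | intermediate
13 | di-tert-butyl (3R,3'S)-3,3'-methylenebis(5,7a-epoxy-2,3,3a,4,5,7a-hexahydro-1H-indole-1-carboxylate), the bis-oxanorbornene cycloadduct (new centres as a mixture; each end passes this stage independently) | CC(C)(C)OC(=O)N1C[C@H](C[C@@H]2CN(C(=O)OC(C)(C)C)C34C=CC(CC24)O3)C2CC3C=CC21O3 | intermediate (not isolated)
14 | di-tert-butyl (3R,3'S)-3,3'-methylenebis(5-hydroxy-2,3,4,5-tetrahydro-1H-indole-1-carboxylate), the bis-cyclohexadienol (C5 centres as a mixture) | CC(C)(C)OC(=O)N1C[C@H](C[C@@H]2CN(C(=O)OC(C)(C)C)C3=C2CC(O)C=C3)C2=C1C=CC(O)C2 | intermediate (not isolated)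
15 | di-tert-butyl (3R,3'S)-3,3'-methylenebis(2,3-dihydro-1H-indole-1-carboxylate) (meso) | CC(C)(C)OC(=O)N1C[C@H](C[C@@H]2CN(C(=O)OC(C)(C)C)c3ccccc32)c2ccccc21 | intermediate
16 | (3R,3'S)-3,3'-methylenebis(2,3-dihydro-1H-indole) (meso) | N1C[C@H](C[C@@H]2CNc3ccccc32)c2ccccc21 | intermediate
17 | 3-chloro-3-methylbut-1-yne | C#CC(C)(C)Cl | starting material
18 | (3R,3'S)-3,3'-methylenebis[1-(2-methylbut-3-yn-2-yl)-2,3-dihydro-1H-indole] | C#CC(C)(C)N1C[C@H](C[C@@H]2CN(C(C)(C)C#C)c3ccccc32)c2ccccc21 | intermediate
19 | (3R,3'S)-3,3'-methylenebis[1-(2-methylbut-3-en-2-yl)-2,3-dihydro-1H-indole] | C=CC(C)(C)N1C[C@H](C[C@@H]2CN(C(C)(C)C=C)c3ccccc32)c2ccccc21 | intermediate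
20 | polonidine A, 3,3'-methylenebis[1-(2-methylbut-3-en-2-yl)-1H-indole] | C=CC(C)(C)n1cc(Cc2cn(C(C)(C)C=C)c3ccccc23)c2ccccc21 | target

**Step count**

Total: 11 steps. Longest linear sequence: 10 steps (5 to 20, steps 2 to 11); step 1 is a one-step branch.

**Steps most likely to fail**

Step 7. Thermal loss of the Boc groups could compete with the slower of the two cycloadditions and expose an unprotected aminofuran that decomposes. The fallback sets out from 11 and carries a carbamate that cannot fragment. Acid 1 is taken through the same Curtius reaction (via 2 and 3) with methanol in place of tert-butanol to give methyl furan-2-ylcarbamate F1. Its sodium salt is alkylated with 11 as in step 6 to give dimethyl [(2R,4S)-2,4-diethenylpentane-1,5-diyl]bis[(furan-2-yl)carbamate] F2. Heating in o-dichlorobenzene at 190 °C should give dimethyl (3R,3'S)-3,3'-methylenebis(2,3-dihydro-1H-indole-1-carboxylate) F3. Hydrolysis with KOH in ethylene glycol/water at 120 °C then returns to the route at 16.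

Step 6. E2 elimination toward a conjugated diene (the β-hydrogen is allylic) could compete with substitution, or the reaction could stall after the first alkylation. The fallback sets out from 11 and forms the N–furan bond last. Displacement with the weakly basic KN(Boc)2 in DMF at 60 °C gives tetra-tert-butyl [(2R,4S)-2,4-diethenylpentane-1,5-diyl]bis(imidodicarbonate) F4. Removal of one Boc group from each nitrogen with Mg(ClO4)2 (cat.) in MeCN at 50 °C gives di-tert-butyl [(2R,4S)-2,4-diethenylpentane-1,5-diyl]dicarbamate F5. Goldberg-type amidation of 2-bromofuran (CuI, N,N'-dimethylethylenediamine, K3PO4, toluene, 90 °C) then returns to the route at 12.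

Step 11. Once the indoles form, the methylene bridge is activated by both of them and could be over-oxidised, or the N-tert-alkyl groups could be cleaved oxidatively. The fallback sets out from 16 and moves the dehydrogenation ahead of the introduction of any alkene. Acceptorless dehydrogenation over Pd/C in refluxing mesitylene gives 3,3'-methylenebis(1H-indole) F6. Direct palladium-catalysed N-tert-prenylation of both indole nitrogens with 2-methylbut-2-ene (Pd(OAc)2, Cu(OAc)2, AgOTf, MeCN, 35 °C) then returns to the route at 20.

Further compounds
F1 | step 7 | methyl furan-2-ylcarbamate | COC(=O)Nc1ccco1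
F2 | step 7 | dimethyl [(2R,4S)-2,4-diethenylpentane-1,5-diyl]bis[(furan-2-yl)carbamate] | COC(=O)N(c1ccco1)C[C@@H](C=C)C[C@@H](C=C)CN(C(=O)OC)c1ccco1
F3 | step 7 | dimethyl (3R,3'S)-3,3'-methylenebis(2,3-dihydro-1H-indole-1-carboxylate) | COC(=O)N1C[C@H](C[C@@H]2CN(C(=O)OC)c3ccccc32)c2ccccc21
F4 | step 6 | tetra-tert-butyl [(2R,4S)-2,4-diethenylpentane-1,5-diyl]bis(imidodicarbonate) | CC(C)(C)OC(=O)N(C(=O)OC(C)(C)C)C[C@@H](C=C)C[C@@H](C=C)CN(C(=O)OC(C)(C)C)C(=O)OC(C)(C)C
F5 | step 6 | di-tert-butyl [(2R,4S)-2,4-diethenylpentane-1,5-diyl]dicarbamate | CC(C)(C)OC(=O)NC[C@@H](C=C)C[C@@H](C=C)CNC(=O)OC(C)(C)C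
F6 | step 11 | 3,3'-methylenebis(1H-indole) | C(c1c[nH]c2ccccc12)c1c[nH]c2ccccc12
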